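**Retrosynthetic overview**
1. Target 21 is cut at C6–C7. A light-driven Ni/HAT coupling of a formyl C–H with a vinyl bromide in 20 closes the oxonane last and gives the α-methylene ketone directly.
2. C4–C5 comes from chelate-controlled allylation of a C4 aldehyde. C3–C4 comes from Cram-chelate vinyl addition to a C2 acetyl group. C16–O–C3 (the oxepane) comes from triflate etherification.
3. C8–C9 comes from 2-bromoallylsilane attack on the C9 oxocarbenium ion. C12 and C11 come from convex-face hydroboration followed by ketone reduction.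
4. The THF ring comes from aldehyde 8, an acetyl-anion equivalent and the internal acetal. The cyclohexene comes from an endo Diels–Alder reaction of enal 4 (from Roche ester) with diene 7.
5. Ring order is cyclohexene, THF, oxepane, oxonane. C15 is the only bought stereocentre, and it relays to all the others.

Convention (one line): locants are asbestinin numbering (C2/C9 = THF C–O carbons, C3 = quaternary C, C4 = octanoate, C6 = ketone, C7 = C=CH2, C11 = OAc, C12 = CHMe, C15 = CHMe, C16 = OCH2); "α" is the convex face carrying H-1 and H-10; C9 of 9 and 10 is an anomeric mixture that converges in step 9.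

**Step 1**
Reactants: 1, methyl (S)-3-hydroxy-2-methylpropanoate
Product: 2, methyl (S)-3-(tert-butyldiphenylsilyloxy)-2-methylpropanoate
Conditions: TBDPSCl, imidazole, DMF, rt
Reagents that add atoms: TBDPSCl, CC(C)(C)[Si](Cl)(c1ccccc1)c1ccccc1
Why: Standard silylation gives an acid-stable ether whose bulk later acts as the "large" group next to C15, and C15 is the bought stereocentre.

**Step 2**
Reactants: 2
Product: 3, (S)-3-(tert-butyldiphenylsilyloxy)-2-methylpropanal
Conditions: DIBAL-H, CH2Cl2, −78 °C
Reagents that add atoms: none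
Why: Partial ester reduction stops at the tetrahedral aluminate at −78 °C, so the α-stereocentre is not epimerised.

**Step 3**
Reactants: 3
Product: 4, (R,E)-5-(tert-butyldiphenylsilyloxy)-4-methylpent-2-enal
Conditions: Ph3P=CHCHO, toluene, 80 °C
Reagents that add atoms: (triphenylphosphoranylidene)acetaldehyde, O=CC=P(c1ccccc1)(c1ccccc1)c1ccccc1
Why: A stabilised-ylide Wittig two-carbon homologation gives the E-enal (C2, C1, C14), and the descriptor change S→R is only a CIP priority change.

**Step 4**
Reactants: 5, 2,2-dimethoxyacetaldehyde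
Product: 6, (E)-5,5-dimethoxypent-3-en-2-one
Conditions: Ph3P=CHC(O)CH3, CH2Cl2, rt
Reagents that add atoms: 1-(triphenylphosphoranylidene)propan-2-one, CC(=O)C=P(c1ccccc1)(c1ccccc1)c1ccccc1
Why: This E-selective stabilised Wittig olefination tolerates the aqueous commercial aldehyde.

**Step 5**
Reactants: 6
Product: 7, (E)-5,5-dimethoxy-2-methylpenta-1,3-diene
Conditions: MePPh3Br, KOtBu, THF, 0 °C
Reagents that add atoms: methyltriphenylphosphonium bromide, C[P+](c1ccccc1)(c1ccccc1)c1ccccc1.[Br-]
Why: Wittig methylenation of the enone carbonyl (1,2-selective) gives the diene C9–C13 with C9 already at the aldehyde oxidation level.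

**Step 6**
Reactants: 4, the enal; 7, the diene
Product: 8, (1S,2R,6S)-6-[(2R)-1-(tert-butyldiphenylsilyloxy)propan-2-yl]-2-(dimethoxymethyl)-4-methylcyclohex-3-ene-1-carbaldehyde (CHO and CH(OMe)2 cis; CHO and side chain trans)
Conditions: Me2AlCl (1.1 equiv, pre-complexed with 4), CH2Cl2, −78 → −40 °C, slow addition of 7
Reagents that add atoms: none
Why: In this Lewis-acid Diels–Alder reaction the 1-substituent and the 3-methyl of the diene both direct C13→C14 and C10→C1; the E-enal fixes C2 and C15 trans, endo-CHO fixes C2 and C9 cis, and the diene adds anti to CH2OTBDPS in the Felkin-type rotamer (Me inside, H outside), which sets C14, C1 and C10 from C15.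

**Step 7**
Reactants: 8
Product: 9, a cis-fused hexahydroisobenzofuran (C2–O–C9 ring) with C2 acetyl on the α face (H-2 β), C9 OMe (anomers), H-1/H-10 α, the C11=C12(Me) alkene, and the C14 side chain α (H-14 β)
Conditions: 1-ethoxyvinyllithium (ethyl vinyl ether, t-BuLi), THF, −78 °C; then PPTS, MeOH–H2O (20:1), rt; then DBU, CH2Cl2, rt
Reagents that add atoms: ethyl vinyl ether, C=COCC (delivers C3 and C18); water, O (ketone oxygen); methanol, CO (exchanges with the C9 OMe)
Why: Acyl-anion addition, enol-ether hydrolysis and intramolecular transacetalisation build the THF ring, and C2, which is α to the ketone, is then equilibrated by DBU to the convex-face acetyl epimer, so the addition selectivity does not matter.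

**Step 8**
Reactants: 9
Product: 10, the C3,C11-diketone (as 9 but with C11=O, H-12 α and C12-Me β)
Conditions: BH3·THF (3 equiv), 0 °C → rt; MeOH quench; then NMO (excess), TPAP (10 mol %), 4 Å MS, CH2Cl2, rt
Reagents that add atoms: N-methylmorpholine N-oxide, C[N+]1([O-])CCOCC1 (C11 oxygen)
Why: Hydroboration places boron on the less substituted C11 and H on C12 from the convex α face, which sets C12; the one-pot N-oxide/TPAP oxidation then turns C–B into the ketone and re-oxidises the transiently reduced C3 carbinol under neutral conditions.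

**Step 9**
Reactants: 10
Product: 11, the C9 α-(2-bromoallyl) diketone (H-9 β; C8 cis to the C2 acetyl and trans to C11)
Conditions: (2-bromoallyl)trimethylsilane, TMSOTf, CH2Cl2, −78 → −30 °C
Reagents that add atoms: (2-bromoallyl)trimethylsilane, C=C(Br)C[Si](C)(C)C
Why: Hosomi–Sakurai substitution occurs via the bicyclic C9 oxocarbenium ion, which the silane attacks on the convex face to set C9, and ketones are far less electrophilic than the ion under these conditions.

**Step 10**
Reactants: 11
Product: 12, the C3 tertiary allylic alcohol (C3 arranged as in 21: OH, CH3, vinyl = C4)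
Conditions: MgBr2·OEt2, then vinylMgBr (1.1 equiv), CH2Cl2–THF, −78 °C
Reagents that add atoms: vinylmagnesium bromide, C=C[Mg]Br
Why: In this Cram-chelate Grignard addition Mg bridges the C3 carbonyl and the THF oxygen, and vinyl attacks from the H-2 side to set C3; chelation activates the methyl ketone well above the hindered α,α′-branched C11 ketone.

**Step 11**
Reactants: 12
Product: 13, the C11 β-alcohol (H-11 α, cis to the C12-Me)
Conditions: NaBH4, MeOH–CH2Cl2, −40 → 0 °C
Reagents that add atoms: none
Why: Substrate-controlled ketone reduction delivers hydride from the open α face, because the β face is covered by the THF ring, placing the C11 oxygen β and cis to the C12 methyl.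

**Step 12**
Reactants: 13
Product: 14, the C11 acetate
Conditions: Ac2O, pyridine, DMAP (cat.), CH2Cl2, 0 °C
Reagents that add atoms: acetic anhydride, CC(=O)OC(C)=O
Why: Acylation is selective for the secondary alcohol, and the tertiary C3–OH does not react at 0 °C.

**Step 13**
Reactants: 14
Product: 15, the C16 primary alcohol with the free C3 tertiary alcohol
Conditions: HF·pyridine, pyridine–THF, rt
Reagents that add atoms: none
Why: Buffered fluoride desilylation leaves the acetate, the vinyl bromide and the tertiary allylic alcohol intact.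

**Step 14**
Reactants: 15
Product: 16, the tricyclic oxepane (C16–O–C3) carrying C3-vinyl and C9-(2-bromoallyl)
Conditions: Tf2O (1.1 equiv), 2,6-lutidine, CH2Cl2, −78 °C → rt
Reagents that add atoms: none
Why: Only the primary alcohol is triflated at −78 °C, and the C3–OH displaces the triflate in a 7-exo-tet intramolecular Williamson-type etherification with C3 retained, since its C–O bond is untouched.

**Step 15**
Reactants: 16
Product: 17, the C4 aldehyde (CHO on quaternary C3)
Conditions: OsO4 (2 mol %), NaIO4, 2,6-lutidine, dioxane–H2O, rt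
Reagents that add atoms: OsO4, O=[Os](=O)(=O)=O, with NaIO4, [Na+].[O-]I(=O)(=O)=O (aldehyde oxygen)
Why: Lemieux–Johnson cleavage takes the monosubstituted vinyl group, while the electron-poor 2-bromoalkene is inert to catalytic osmylation.

**Step 16**
Reactants: 17
Product: 18, the C4 homoallylic alcohol (C4 as in 21; C4–O and C3–O threo)
Conditions: MgBr2·OEt2 (3 equiv), allyltributylstannane, CH2Cl2, −78 → −20 °C
Reagents that add atoms: allyltributylstannane, C=CC[Sn](CCCC)(CCCC)CCCC
Why: In this chelation-controlled (Keck-type) allylation Mg ties the aldehyde to the oxepane oxygen, and the stannane attacks from the CH3 side of C3, away from C2, giving the (4R)-carbinol.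

**Step 17**
Reactants: 18
Product: 19, the C4 octanoate
Conditions: octanoyl chloride, pyridine, DMAP, CH2Cl2, rt
Reagents that add atoms: octanoyl chloride, CCCCCCCC(=O)Cl
Why: DMAP-catalysed acylation acts on the only free hydroxyl and retains configuration at C4.

**Step 18**
Reactants: 19
Product: 20, the β-octanoyloxy aldehyde (C6 = CHO) bearing the C9 2-bromoallyl group
Conditions: OsO4 (2 mol %), NaIO4, 2,6-lutidine, dioxane–H2O, 0 °C → rt
Reagents that add atoms: OsO4, O=[Os](=O)(=O)=O, with NaIO4, [Na+].[O-]I(=O)(=O)=O (aldehyde oxygen)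
Why: A second chemoselective Lemieux–Johnson cleavage is run near neutral pH so the β-acyloxy aldehyde does not eliminate.

**Step 19**
Reactants: 20
Product: 21, asbestinin 16
Conditions: Ir[dF(CF3)ppy]2(dtbbpy)PF6 (2 mol %), NiBr2·dtbbpy (20 mol %), quinuclidine (30 mol %), Na2CO3, 1,4-dioxane (about 1 mM, slow addition of 20), 450 nm LEDs, 25 °C
Reagents that add atoms: none
Why: Proposed new method: an intramolecular formyl C–H/vinyl bromide coupling that closes a nine-membered ring, in which excited Ir(III) oxidises quinuclidine to its radical cation, this abstracts the hydridic, unhindered formyl H (selectivity over ether C–H is implied by dioxane being a usable solvent), Ni(0) inserts into the C7–Br bond, the tethered C6 acyl radical is captured at Ni(II), reductive elimination from acyl(vinyl)Ni(III) forms C6–C7 and the enone in one step, and Ir(II) returns Ni(I) to Ni(0); the cis, convex-face C3 and C8 chains on the THF pre-organise closure, no stereocentre is touched, and the closest known chemistry is intermolecular aldehyde C–H arylation by HAT/photoredox/nickel triple catalysis and Cr/Ni vinyl halide–aldehyde closure of this ring type.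

**Compound list**
1 | methyl (S)-3-hydroxy-2-methylpropanoate | COC(=O)[C@@H](C)CO | starting material
2 | TBDPS ether of 1 | COC(=O)[C@@H](C)CO[Si](c1ccccc1)(c1ccccc1)C(C)(C)C | intermediate
3 | (S)-3-(TBDPSO)-2-methylpropanal | O=C[C@@H](C)CO[Si](c1ccccc1)(c1ccccc1)C(C)(C)C | intermediate
4 | (R,E)-5-(TBDPSO)-4-methylpent-2-enal | O=C/C=C/[C@@H](C)CO[Si](c1ccccc1)(c1ccccc1)C(C)(C)C | intermediate
5 | 2,2-dimethoxyacetaldehyde | COC(OC)C=O | starting material
6 | (E)-5,5-dimethoxypent-3-en-2-one | CC(=O)/C=C/C(OC)OC | intermediate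
7 | (E)-5,5-dimethoxy-2-methylpenta-1,3-diene | C=C(C)/C=C/C(OC)OC | intermediate
8 | Diels–Alder aldehyde | O=C[C@H]1[C@@H](CC(C)=C[C@H]1C(OC)OC)[C@@H](C)CO[Si](c1ccccc1)(c1ccccc1)C(C)(C)C | intermediate
9 | C2-acetyl/C9-OMe hexahydroisobenzofuran | COC1O[C@H](C(C)=O)[C@H]2[C@@H](CC(C)=C[C@H]21)[C@@H](C)CO[Si](c1ccccc1)(c1ccccc1)C(C)(C)C | intermediate
10 | C3,C11-diketone | COC1O[C@H](C(C)=O)[C@H]2[C@@H](C[C@@H](C)C(=O)[C@H]21)[C@@H](C)CO[Si](c1ccccc1)(c1ccccc1)C(C)(C)C | intermediate
11 | C9-(2-bromoallyl) diketone | C=C(Br)C[C@@H]1O[C@H](C(C)=O)[C@H]2[C@@H](C[C@@H](C)C(=O)[C@H]21)[C@@H](C)CO[Si](c1ccccc1)(c1ccccc1)C(C)(C)C | intermediate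
12 | C3 tertiary allylic alcohol | C=C(Br)C[C@@H]1O[C@H]([C@@](C)(O)C=C)[C@H]2[C@@H](C[C@@H](C)C(=O)[C@H]21)[C@@H](C)CO[Si](c1ccccc1)(c1ccccc1)C(C)(C)C | intermediate
13 | C11 alcohol | C=C(Br)C[C@@H]1O[C@H]([C@@](C)(O)C=C)[C@H]2[C@@H](C[C@@H](C)[C@@H](O)[C@H]21)[C@@H](C)CO[Si](c1ccccc1)(c1ccccc1)C(C)(C)C | intermediate
14 | C11 acetate | C=C(Br)C[C@@H]1O[C@H]([C@@](C)(O)C=C)[C@H]2[C@@H](C[C@@H](C)[C@@H](OC(C)=O)[C@H]21)[C@@H](C)CO[Si](c1ccccc1)(c1ccccc1)C(C)(C)C | intermediate
15 | C16-OH/C3-OH diol | C=C(Br)C[C@@H]1O[C@H]([C@@](C)(O)C=C)[C@H]2[C@@H](C[C@@H](C)[C@@H](OC(C)=O)[C@H]21)[C@@H](C)CO | intermediate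
16 | oxepane tricycle (C3 vinyl) | C=C(Br)C[C@@H]2O[C@H]3[C@H]4[C@@H](C[C@@H](C)[C@@H](OC(C)=O)[C@H]42)[C@@H](C)CO[C@@]3(C)C=C | intermediate
17 | C4 aldehyde | C=C(Br)C[C@@H]2O[C@H]3[C@H]4[C@@H](C[C@@H](C)[C@@H](OC(C)=O)[C@H]42)[C@@H](C)CO[C@@]3(C)C=O | intermediate
18 | C4 homoallylic alcohol | C=C(Br)C[C@@H]2O[C@H]3[C@H]4[C@@H](C[C@@H](C)[C@@H](OC(C)=O)[C@H]42)[C@@H](C)CO[C@@]3(C)[C@H](O)CC=C | intermediate
19 | C4 octanoate | C=C(Br)C[C@@H]2O[C@H]3[C@H]4[C@@H](C[C@@H](C)[C@@H](OC(C)=O)[C@H]42)[C@@H](C)CO[C@@]3(C)[C@H](OC(=O)CCCCCCC)CC=C | intermediate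
20 | C6 aldehyde/C7 vinyl bromide | C=C(Br)C[C@@H]2O[C@H]3[C@H]4[C@@H](C[C@@H](C)[C@@H](OC(C)=O)[C@H]42)[C@@H](C)CO[C@@]3(C)[C@H](OC(=O)CCCCCCC)CC=O | intermediate
21 | asbestinin 16 | C=C1C[C@@H]2O[C@H]3[C@H]4[C@@H](C[C@@H](C)[C@@H](OC(C)=O)[C@H]42)[C@@H](C)CO[C@@]3(C)[C@H](OC(=O)CCCCCCC)CC1=O | target

**Step count**
Total steps: 19. Longest linear sequence: 17 (1 → 21 through steps 1–3 and 6–19).

**Steps most likely to fail**
1. Step 19, the proposed new macrocyclisation. The risks are slow capture of the acyl radical, competing HAT at ether C–H bonds, and base-induced loss of octanoate. The fallback uses known chemistry: Nozaki–Hiyama–Kishi closure of 20 (CrCl2, catalytic NiCl2, DMSO, high dilution) to the C6 allylic alcohol, then Dess–Martin oxidation to 21. This costs one extra step.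
2. Step 6, the Diels–Alder reaction. The risks are only moderate facial control from C15 and survival of the acetal under Me2AlCl. The fallback replaces the cycloaddition with stepwise ring construction:
   - Make the (E)-enoate of 3 as its (E)-4,4-dimethoxybut-2-enyl ester.
   - Add methallylcuprate/TMSCl anti to CH2OTBDPS, and let the silyl ketene acetal undergo Ireland–Claisen rearrangement to form C1–C10.
   - Close C11=C12 by ring-closing metathesis and adjust the acid to aldehyde 8.
3. Step 10, the vinyl addition to the diketone. The risks are attack or enolisation at C11 and erosion of C12. The fallback changes the masking strategy: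
   - Stop step 7 at the C3 dimethyl ketal.
   - Carry C11 through hydroboration–oxidation, NaBH4 and Ac2O first.
   - Hydrolyse the ketal, equilibrate C2 with DBU, and do the bromoallylation and chelate vinyl addition on a mono-ketone. This costs one extra step.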